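At early times the open intermediate leaves by two paths, to side product and, through second catalyst and reagent, to target. The question is how the rates of those two paths compare as the run ages.

the same everywhere: free catalyst 0.20 mM; second catalyst 1.8 mM

|  | starting material | reagent | remark | time |
|---|---|---|---|---|
| alder | 0.10 M | 0.24 M | run made earlier |  |
| birch | 0.40 M | 0.24 M | run made earlier |  |
| flask | 0.20 M | 0.240 M |  | 2.0 h |

- alder (time / min: side product / %, target / %): 20.0: 66.9, 11.6; 40.0: 82.6, 14.5; 60.0: 83.6, 12.1; 80.0: 83.9, 14.6; 90.0: 85.9, 14.0; 120: 85.1, 13.4
- birch (time / min: side product / %, target / %): 20.0: 66.9, 9.3; 40.0: 82.0, 12.4; 60.0: 85.1, 13.5; 80.0: 85.1, 12.2; 90.0: 86.1, 12.4; 120: 86.8, 15.0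

(scatter of a reading: 1 percentage point)

* ratio of side product to target at 50 s
* ratio of side product to target at 10 min
* ratio of side product to target at 2.0 h
* which of side product and target there is more of at 2.0 h

- the analysis behind the earlier runs scatters by 1 percentage point, standard deviation
- reactions considered so far: open intermediate -> side product; starting material + free catalyst <-> free catalyst + open intermediate; second catalyst + open intermediate <-> catalyst intermediate; reagent + catalyst intermediate -> second catalyst + target

The feed into both products is described here by a first-order rate constant k, read from what has reached them at 20.0 min: 0.0769 /min in alder and 0.0718 /min in birch. In the flask, taking alder's k, this feed falls to 0.463 of its starting value at 10 min and to 9.88 × 10⁻⁵ at 2.0 h. That slowing acts on both paths, so it cancels from their ratio.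

The target path is taken here to slow in proportion to the reagent left, and u is the share of the reagent's charge used by the end, each target taking one reagent. The late ratio R, side product over target summed over the readings from 80.0 min on, is 6.07 in alder and 6.52 in birch. So u reads 0.0589 in alder and 0.222 in birch, which spends more reagent. An even split, ratio one, is the plain zero of the scale, but the useful zero is the ratio with reagent as charged. Multiplying R by the mean reagent factor, the mean of its start and end values, gives 5.89 and 5.79. Their mean is S, the selectivity factor: side-product rate over target rate at the charged reagent and second catalyst, 5.84.

For the flask, my own reckoning gives u = 0.122, so the ratio should rise from about 5.84 through 6.04 to 6.22. The forecast differs in direction, falling through 6.7, 6.5 and 6.3 with side product ahead; of the start it says: “Early ratios may run slightly higher”.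

The flask gives 5.83, 5.99 and 6.15, a ratio that rises, with side product ahead; the forecast's values stand within their tolerance.

    open intermediate → side product (k = 0.00900 /s)
    starting material + free catalyst ⇌ free catalyst + open intermediate (K = 0.240, k = 15.0 /M/s)
    second catalyst + open intermediate ⇌ catalyst intermediate (K = 0.180 /M, k = 9.20 /M/s)
    reagent + catalyst intermediate → second catalyst + target (k = 22.0 /M/s)

At 0.200 h the flask's second catalyst stood at 99.8% of its charge, with catalyst intermediate at 0.168%. Set against the final ratio, S implies a mean reagent factor of 0.950, which lies between the reagent's full charge and the 88.3% of it left at 2.00 h. A neighbouring flask, the same but for its second catalyst, holds a quarter of that charge, 4.5 × 10⁻⁴ M. Taking the target rate in proportion to second catalyst, S becomes 23.4, and the end ratio 23.8. That neighbouring flask, as computed, gives 23.3 at 50 s and 23.6 at 2.0 h.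

All runs were computed from invented constants.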